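## Retrosynthetic overview

1. The last bond is the C8 ester: the 8β‑hydroxy germacranolide is acylated with (2R,3S)‑2,3‑dimethyloxirane‑2‑carboxylic acid, made from tiglyl alcohol by Sharpless epoxidation and oxidation.
2. Key disconnection C7–C8: a SmI2 ketyl radical from a C8 aldehyde adds to the β‑carbon of a 3‑(acetoxymethyl)butenolide and the resulting enolate loses acetate. One step closes the ten‑membered ring, sets C7 and C8 and unveils the α‑methylene lactone.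
3. The butenolide comes from ring‑closing metathesis of a 2‑(acetoxymethyl)acrylate of a divinyl carbinol; C6 is set by catalytic asymmetric vinylation of a Z‑enal; the C8 aldehyde is carried as an allyl group and freed by Lemieux–Johnson cleavage.
4. The chain is joined at C1–C2 by Negishi coupling of a Z‑iodoalkene (propargyl alcohol, allylmagnesium bromide, iodine) with the alkylzinc from 4‑methyl‑5,6‑dihydro‑2H‑pyran‑2‑one (ring‑locked Z‑C4=C5); Sharpless epoxidation of the C14 allylic alcohol sets C1 and C10.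
5. Ring order: 1,10‑oxirane, then butenolide, then ten‑membered carbocycle; the side‑chain oxirane is made separately.

Assumption: 4‑methyl‑5,6‑dihydro‑2H‑pyran‑2‑one is bought as a catalogue compound, and germacrane numbering (ring C1–C10, lactone carbons C11–C13, C14 on C10, C15 on C4) is used in the text.

## Route

Step 1
Reactants: 1 prop‑2‑yn‑1‑ol; 2 allylmagnesium bromide
Product: 4 (2Z)‑2‑(iodomethylidene)pent‑4‑en‑1‑ol, via 4‑allyl‑2,5‑dihydro‑1,2‑oxamagnesole 3 (not isolated)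
Conditions: 2 (2.5 equiv), CuI (10 mol%), Et2O, 0 °C → rt; then I2 (1.3 equiv), THF, −30 → 0 °C
Reagents that add atoms: iodine, [I][I]
Why: Hydroxyl‑directed anti‑carbomagnesiation of the alkyne (Duboudin reaction) puts allyl on the inner carbon and magnesium on the terminal carbon cis to CH2O in a five‑membered chelate, so iodinolysis with retention gives only the Z‑iodoalkene.

Step 2
Reactants: 5 4‑methyl‑5,6‑dihydro‑2H‑pyran‑2‑one
Product: 8 methyl (2Z)‑5‑iodo‑3‑methylpent‑2‑enoate, via trimethylsilyl (2Z)‑5‑iodo‑3‑methylpent‑2‑enoate 6 (not isolated), via (2Z)‑5‑iodo‑3‑methylpent‑2‑enoic acid 7 (not isolated)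
Conditions: NaI (1.5 equiv), Me3SiCl (1.5 equiv), MeCN, 0 °C → rt; then MeOH, rt
Reagents that add atoms: sodium iodide, [Na+].[I-]; methanol, CO
Why: Iodotrimethylsilane made in the flask silylates the lactone carbonyl and iodide opens the ring by SN2 attack at the O–CH2 carbon (lactone cleavage to an ω‑iodo ester), the ring‑locked Z‑alkene is not touched, and methanol esterifies the acid under the acid present.

Step 3
Reactants: 8 methyl (2Z)‑5‑iodo‑3‑methylpent‑2‑enoate; 4 (2Z)‑2‑(iodomethylidene)pent‑4‑en‑1‑ol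
Product: 10 methyl (2Z,6Z)‑7‑(hydroxymethyl)‑3‑methyldeca‑2,6,9‑trienoate, via methyl (2Z)‑5‑(iodozincio)‑3‑methylpent‑2‑enoate 9 (not isolated)
Conditions: Zn dust (3 equiv, activated by BrCH2CH2Br and Me3SiCl), LiCl, THF, 35 °C; then 4 (0.6 equiv), Pd(PPh3)4 (5 mol%), THF, rt → 45 °C
Reagents that add atoms: none
Why: Zinc inserts into the primary C–I bond and the ester‑tolerant alkylzinc iodide couples with the vinyl iodide under zerovalent palladium catalysis (Negishi coupling) with retention of alkene geometry, the free alcohol being tolerated by the weakly basic zinc reagent.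

Step 4
Reactants: 10 methyl (2Z,6Z)‑7‑(hydroxymethyl)‑3‑methyldeca‑2,6,9‑trienoate
Product: 11 methyl (2Z)‑5‑[(2R,3S)‑3‑(hydroxymethyl)‑3‑(prop‑2‑en‑1‑yl)oxiran‑2‑yl]‑3‑methylpent‑2‑enoate
Conditions: Ti(OiPr)4 (0.3 equiv), L‑(+)‑diethyl tartrate (0.36 equiv), t‑BuOOH (2 equiv, in decane), 4 Å molecular sieves, CH2Cl2, −20 °C
Reagents that add atoms: tert‑butyl hydroperoxide, CC(C)(C)OO
Why: Sharpless asymmetric epoxidation touches only the allylic‑alcohol alkene (enoate and terminal alkene are inert), and L‑(+)‑tartrate delivers oxygen to the face that gives the (1R,10S) epoxide, the Z‑alkene geometry becoming the trans relationship of C2 and C9 across the oxirane.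

Step 5
Reactants: 11 methyl (2Z)‑5‑[(2R,3S)‑3‑(hydroxymethyl)‑3‑(prop‑2‑en‑1‑yl)oxiran‑2‑yl]‑3‑methylpent‑2‑enoate
Product: 12 (2Z)‑5‑[(2R,3S)‑3‑(hydroxymethyl)‑3‑(prop‑2‑en‑1‑yl)oxiran‑2‑yl]‑3‑methylpent‑2‑en‑1‑ol
Conditions: i‑Bu2AlH (3.5 equiv), CH2Cl2, −78 °C; aq. potassium sodium tartrate
Reagents that add atoms: none
Why: 1,2‑Reduction of the conjugated ester by i‑Bu2AlH at −78 °C gives the Z‑allylic alcohol, and at this temperature the 2,3‑epoxy alcohol (as its aluminium alkoxide) is not opened.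

Step 6
Reactants: 12 (2Z)‑5‑[(2R,3S)‑3‑(hydroxymethyl)‑3‑(prop‑2‑en‑1‑yl)oxiran‑2‑yl]‑3‑methylpent‑2‑en‑1‑ol
Product: 13 (2Z)‑5‑[(2R,3S)‑3‑(hydroxymethyl)‑3‑(prop‑2‑en‑1‑yl)oxiran‑2‑yl]‑3‑methylpent‑2‑enal
Conditions: activated MnO2 (15 equiv), CH2Cl2, rt
Reagents that add atoms: none
Why: MnO2 oxidises only the allylic primary alcohol (the epoxy‑carbinol hydroxyl is not allylic) and gives the Z‑enal under neutral conditions.

Step 7
Reactants: 13 (2Z)‑5‑[(2R,3S)‑3‑(hydroxymethyl)‑3‑(prop‑2‑en‑1‑yl)oxiran‑2‑yl]‑3‑methylpent‑2‑enal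
Product: 14 [(2S,3R)‑3‑[(3Z)‑3‑methyl‑5‑oxopent‑3‑en‑1‑yl]‑2‑(prop‑2‑en‑1‑yl)oxiran‑2‑yl]methyl acetate
Conditions: Ac2O (1.5 equiv), Et3N, DMAP (5 mol%), CH2Cl2, 0 °C
Reagents that add atoms: acetic anhydride, CC(=O)OC(C)=O
Why: O‑Acetylation of the only free hydroxyl installs the C14 acetate of the target.

Step 8
Reactants: 14 [(2S,3R)‑3‑[(3Z)‑3‑methyl‑5‑oxopent‑3‑en‑1‑yl]‑2‑(prop‑2‑en‑1‑yl)oxiran‑2‑yl]methyl acetate; 15 vinylmagnesium bromide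
Product: 17 [(2S,3R)‑3‑[(3Z,5S)‑5‑hydroxy‑3‑methylhepta‑3,6‑dien‑1‑yl]‑2‑(prop‑2‑en‑1‑yl)oxiran‑2‑yl]methyl acetate, via divinylzinc 16 (not isolated)
Conditions: 15 (3.6 equiv), ZnCl2 (1.8 equiv), THF/toluene, 0 °C, magnesium halide precipitated by 1,4‑dioxane; (−)‑MIB [(2S)‑3‑exo‑morpholinoisoborneol, 10 mol%], toluene, −30 → 0 °C, then 14
Reagents that add atoms: none
Why: Amino‑alcohol‑catalysed enantioselective addition of a vinylzinc reagent to an enal (Oppolzer–Noyori type), in which (−)‑MIB directs vinyl to the Si face as in the ethylation of benzaldehyde and so sets C6 (descriptor S here, the same centre becomes 6R once C7 is part of the lactone), with acetate and epoxide inert to the zinc reagent.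

Step 9
Reactants: 17 [(2S,3R)‑3‑[(3Z,5S)‑5‑hydroxy‑3‑methylhepta‑3,6‑dien‑1‑yl]‑2‑(prop‑2‑en‑1‑yl)oxiran‑2‑yl]methyl acetate; 18 2‑(bromomethyl)prop‑2‑enoic acid
Product: 20 (3S,4Z)‑7‑[(2R,3S)‑3‑(acetoxymethyl)‑3‑(prop‑2‑en‑1‑yl)oxiran‑2‑yl]‑5‑methylhepta‑1,4‑dien‑3‑yl 2‑(acetoxymethyl)prop‑2‑enoate, via (3S,4Z)‑7‑[(2R,3S)‑3‑(acetoxymethyl)‑3‑(prop‑2‑en‑1‑yl)oxiran‑2‑yl]‑5‑methylhepta‑1,4‑dien‑3‑yl 2‑(bromomethyl)prop‑2‑enoate 19 (not isolated)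
Conditions: 18 (1.3 equiv), DCC (1.4 equiv), DMAP (10 mol%), CH2Cl2, −20 → 0 °C; then n‑Bu4NOAc (2 equiv), 0 °C → rt
Reagents that add atoms: tetrabutylammonium acetate, CCCC[N+](CCCC)(CCCC)CCCC.CC(=O)[O-]
Why: Steglich esterification of the secondary alcohol (C6 untouched) is followed in the same flask by displacement of the allylic bromide by acetate, where SN2 and SN2' attack on the 2‑(bromomethyl)acrylate give the same product and the base‑sensitive butenolide is not yet present.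

Step 10
Reactants: 20 (3S,4Z)‑7‑[(2R,3S)‑3‑(acetoxymethyl)‑3‑(prop‑2‑en‑1‑yl)oxiran‑2‑yl]‑5‑methylhepta‑1,4‑dien‑3‑yl 2‑(acetoxymethyl)prop‑2‑enoate
Product: 21 {(5R)‑5‑[(1Z)‑4‑[(2R,3S)‑3‑(acetoxymethyl)‑3‑(prop‑2‑en‑1‑yl)oxiran‑2‑yl]‑2‑methylbut‑1‑en‑1‑yl]‑2‑oxo‑2,5‑dihydrofuran‑3‑yl}methyl acetate
Conditions: second‑generation Grubbs catalyst RuCl2(=CHPh)(PCy3)(H2IMes) (5 mol%), CH2Cl2 (1 mM), 40 °C
Reagents that add atoms: none
Why: Ring‑closing metathesis between the C7 vinyl group and the acrylate gives the five‑membered butenolide much faster than any reaction of the remote allyl group at 1 mM, the trisubstituted C4=C5 alkene is inert, and C6 is unaffected (its descriptor becomes R only because C7 now outranks C5).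

Step 11
Reactants: 21 {(5R)‑5‑[(1Z)‑4‑[(2R,3S)‑3‑(acetoxymethyl)‑3‑(prop‑2‑en‑1‑yl)oxiran‑2‑yl]‑2‑methylbut‑1‑en‑1‑yl]‑2‑oxo‑2,5‑dihydrofuran‑3‑yl}methyl acetate
Product: 23 {(5R)‑5‑[(1Z)‑4‑[(2R,3S)‑3‑(acetoxymethyl)‑3‑(2‑oxoethyl)oxiran‑2‑yl]‑2‑methylbut‑1‑en‑1‑yl]‑2‑oxo‑2,5‑dihydrofuran‑3‑yl}methyl acetate, via {(5R)‑5‑[(1Z)‑4‑[(2R,3S)‑3‑(acetoxymethyl)‑3‑(2,3‑dihydroxypropyl)oxiran‑2‑yl]‑2‑methylbut‑1‑en‑1‑yl]‑2‑oxo‑2,5‑dihydrofuran‑3‑yl}methyl acetate 22 (not isolated)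
Conditions: OsO4 (2 mol%), NaIO4 (4 equiv), 2,6‑lutidine (2 equiv), 1,4‑dioxane/H2O 3:1, 0 °C → rt; crude aldehyde used at once
Reagents that add atoms: osmium tetroxide, O=[Os](=O)(=O)=O; sodium periodate, [Na+].[O-]I(=O)(=O)=O
Why: In this Lemieux–Johnson cleavage OsO4 dihydroxylates the unhindered monosubstituted alkene in preference to the electron‑poor butenolide and the hindered Z‑trisubstituted alkene deactivated by its allylic acyloxy group, and periodate cleaves the diol to the C8 aldehyde under lutidine buffering that spares the epoxide.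

Step 12
Reactants: 23 {(5R)‑5‑[(1Z)‑4‑[(2R,3S)‑3‑(acetoxymethyl)‑3‑(2‑oxoethyl)oxiran‑2‑yl]‑2‑methylbut‑1‑en‑1‑yl]‑2‑oxo‑2,5‑dihydrofuran‑3‑yl}methyl acetate
Product: 24 (1R,6R,7R,8R,10S)‑14‑acetoxy‑1,10‑epoxy‑8‑hydroxygermacra‑4(Z),11(13)‑dien‑12,6‑olide
Conditions: SmI2 (2.5 equiv, 0.1 M in THF), THF, −78 °C, 23 added over 6 h (final 1 mM), then −78 → −30 °C; sat. aq. NH4Cl at −30 °C
Reagents that add atoms: none
Why: Proposed new method: single‑electron reduction of the aldehyde by SmI2 gives a C8 ketyl radical that adds to C7, the β‑carbon of the butenolide, and closes the ten‑membered ring (the Z‑alkene, the epoxide and the lactone ring restrict the chain, and ketyl formation is reversible so high dilution suffices); attack anti to the C5 substituent gives the trans lactone (7R), and a samarium bridge between ketyl oxygen and lactone carbonyl, which needs the C8 oxygen cis to C11 across the new bond, is expected to give 8R; a second electron gives the samarium enolate, which expels the C13 acetate (E1cB) to unveil the α‑methylene lactone; the closest known reactions are SmI2 ketyl–olefin couplings of aldehydes with acrylates, SmI2 ketyl–olefin cyclisations to eight‑membered rings and anti‑selective radical additions to γ‑substituted butenolides.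

Step 13
Reactants: 25 (2E)‑2‑methylbut‑2‑en‑1‑ol
Product: 26 [(2S,3S)‑2,3‑dimethyloxiran‑2‑yl]methanol
Conditions: Ti(OiPr)4 (10 mol%), L‑(+)‑diethyl tartrate (12 mol%), t‑BuOOH (2 equiv), 4 Å molecular sieves, CH2Cl2, −20 °C
Reagents that add atoms: tert‑butyl hydroperoxide, CC(C)(C)OO
Why: Sharpless asymmetric epoxidation of an E‑trisubstituted allylic alcohol with L‑(+)‑tartrate gives the (2S,3S) epoxy alcohol, the E geometry fixing the cis relationship of the two methyl groups.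

Step 14
Reactants: 26 [(2S,3S)‑2,3‑dimethyloxiran‑2‑yl]methanol
Product: 27 (2R,3S)‑2,3‑dimethyloxirane‑2‑carboxylic acid
Conditions: RuCl3 (2 mol%), NaIO4 (4 equiv), CCl4/MeCN/H2O 2:2:3, rt
Reagents that add atoms: water, O
Why: Catalytic RuO4 formed from RuCl3 and periodate (Sharpless conditions) oxidises the primary alcohol through the aldehyde hydrate to the acid without touching the epoxide, and the C2 descriptor changes from S to R only because CO2H outranks C3.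

Step 15
Reactants: 24 (1R,6R,7R,8R,10S)‑14‑acetoxy‑1,10‑epoxy‑8‑hydroxygermacra‑4(Z),11(13)‑dien‑12,6‑olide; 27 (2R,3S)‑2,3‑dimethyloxirane‑2‑carboxylic acid
Product: 29 (1R,6R,7R,8R,10S)‑14‑acetoxy‑1,10‑epoxy‑8‑{[(2R,3S)‑2,3‑dimethyloxiran‑2‑yl]carbonyloxy}germacra‑4(Z),11(13)‑dien‑12,6‑olide, via (2R,3S)‑2,3‑dimethyloxirane‑2‑carboxylic 2,4,6‑trichlorobenzoic anhydride 28 (not isolated)
Conditions: 27 (1.5 equiv), 2,4,6‑trichlorobenzoyl chloride (1.5 equiv), Et3N (2 equiv), toluene, rt; then 24, DMAP (2 equiv), toluene, rt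
Reagents that add atoms: none
Why: Yamaguchi esterification acylates the hindered 8β‑hydroxyl through the mixed anhydride with retention at C8, without epimerising the α‑quaternary epoxy acid or opening either epoxide.

## Compound list

1 | prop‑2‑yn‑1‑ol | C#CCO | starting material
2 | allylmagnesium bromide | C=CC[Mg]Br | starting material
3 | 4‑allyl‑2,5‑dihydro‑1,2‑oxamagnesole | C=CCC1=C[Mg]OC1 | intermediate
4 | (2Z)‑2‑(iodomethylidene)pent‑4‑en‑1‑ol | OC/C(CC=C)=C\I | intermediate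
5 | 4‑methyl‑5,6‑dihydro‑2H‑pyran‑2‑one | CC1=CC(=O)OCC1 | starting material
6 | trimethylsilyl (2Z)‑5‑iodo‑3‑methylpent‑2‑enoate | C[Si](C)(C)OC(=O)/C=C(/C)CCI | intermediate
7 | (2Z)‑5‑iodo‑3‑methylpent‑2‑enoic acid | OC(=O)/C=C(/C)CCI | intermediate
8 | methyl (2Z)‑5‑iodo‑3‑methylpent‑2‑enoate | COC(=O)/C=C(/C)CCI | intermediate
9 | methyl (2Z)‑5‑(iodozincio)‑3‑methylpent‑2‑enoate | COC(=O)/C=C(/C)CC[Zn]I | intermediate
10 | methyl (2Z,6Z)‑7‑(hydroxymethyl)‑3‑methyldeca‑2,6,9‑trienoate | COC(=O)/C=C(/C)CC/C=C(\CO)CC=C | intermediate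
11 | methyl (2Z)‑5‑[(2R,3S)‑3‑(hydroxymethyl)‑3‑(prop‑2‑en‑1‑yl)oxiran‑2‑yl]‑3‑methylpent‑2‑enoate | COC(=O)/C=C(/C)CC[C@H]1O[C@]1(CO)CC=C | intermediate
12 | (2Z)‑5‑[(2R,3S)‑3‑(hydroxymethyl)‑3‑(prop‑2‑en‑1‑yl)oxiran‑2‑yl]‑3‑methylpent‑2‑en‑1‑ol | OC/C=C(/C)CC[C@H]1O[C@]1(CO)CC=C | intermediate
13 | (2Z)‑5‑[(2R,3S)‑3‑(hydroxymethyl)‑3‑(prop‑2‑en‑1‑yl)oxiran‑2‑yl]‑3‑methylpent‑2‑enal | O=C/C=C(/C)CC[C@H]1O[C@]1(CO)CC=C | intermediate
14 | [(2S,3R)‑3‑[(3Z)‑3‑methyl‑5‑oxopent‑3‑en‑1‑yl]‑2‑(prop‑2‑en‑1‑yl)oxiran‑2‑yl]methyl acetate | O=C/C=C(/C)CC[C@H]1O[C@]1(COC(C)=O)CC=C | intermediate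
15 | vinylmagnesium bromide | C=C[Mg]Br | starting material
16 | divinylzinc | C=C[Zn]C=C | intermediate
17 | [(2S,3R)‑3‑[(3Z,5S)‑5‑hydroxy‑3‑methylhepta‑3,6‑dien‑1‑yl]‑2‑(prop‑2‑en‑1‑yl)oxiran‑2‑yl]methyl acetate | C=C[C@H](O)/C=C(/C)CC[C@H]1O[C@]1(COC(C)=O)CC=C | intermediate
18 | 2‑(bromomethyl)prop‑2‑enoic acid | C=C(CBr)C(=O)O | starting material
19 | (3S,4Z)‑7‑[(2R,3S)‑3‑(acetoxymethyl)‑3‑(prop‑2‑en‑1‑yl)oxiran‑2‑yl]‑5‑methylhepta‑1,4‑dien‑3‑yl 2‑(bromomethyl)prop‑2‑enoate | C=C[C@H](OC(=O)C(=C)CBr)/C=C(/C)CC[C@H]1O[C@]1(COC(C)=O)CC=C | intermediate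
20 | (3S,4Z)‑7‑[(2R,3S)‑3‑(acetoxymethyl)‑3‑(prop‑2‑en‑1‑yl)oxiran‑2‑yl]‑5‑methylhepta‑1,4‑dien‑3‑yl 2‑(acetoxymethyl)prop‑2‑enoate | C=C[C@H](OC(=O)C(=C)COC(C)=O)/C=C(/C)CC[C@H]1O[C@]1(COC(C)=O)CC=C | intermediate
21 | {(5R)‑5‑[(1Z)‑4‑[(2R,3S)‑3‑(acetoxymethyl)‑3‑(prop‑2‑en‑1‑yl)oxiran‑2‑yl]‑2‑methylbut‑1‑en‑1‑yl]‑2‑oxo‑2,5‑dihydrofuran‑3‑yl}methyl acetate | O=C1O[C@@H](C=C1COC(C)=O)/C=C(/C)CC[C@H]2O[C@]2(COC(C)=O)CC=C | intermediate
22 | {(5R)‑5‑[(1Z)‑4‑[(2R,3S)‑3‑(acetoxymethyl)‑3‑(2,3‑dihydroxypropyl)oxiran‑2‑yl]‑2‑methylbut‑1‑en‑1‑yl]‑2‑oxo‑2,5‑dihydrofuran‑3‑yl}methyl acetate (both carbinol epimers) | O=C1O[C@@H](C=C1COC(C)=O)/C=C(/C)CC[C@H]2O[C@]2(COC(C)=O)CC(O)CO | intermediate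
23 | {(5R)‑5‑[(1Z)‑4‑[(2R,3S)‑3‑(acetoxymethyl)‑3‑(2‑oxoethyl)oxiran‑2‑yl]‑2‑methylbut‑1‑en‑1‑yl]‑2‑oxo‑2,5‑dihydrofuran‑3‑yl}methyl acetate | O=C1O[C@@H](C=C1COC(C)=O)/C=C(/C)CC[C@H]2O[C@]2(COC(C)=O)CC=O | intermediate
24 | (1R,6R,7R,8R,10S)‑14‑acetoxy‑1,10‑epoxy‑8‑hydroxygermacra‑4(Z),11(13)‑dien‑12,6‑olide | C=C1C(=O)O[C@@H]2/C=C(/C)CC[C@H]3O[C@]3(COC(C)=O)C[C@@H](O)[C@@H]12 | intermediate
25 | (2E)‑2‑methylbut‑2‑en‑1‑ol | C/C=C(\C)CO | starting material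
26 | [(2S,3S)‑2,3‑dimethyloxiran‑2‑yl]methanol | OC[C@]1(C)O[C@H]1C | intermediate
27 | (2R,3S)‑2,3‑dimethyloxirane‑2‑carboxylic acid | OC(=O)[C@]1(C)O[C@H]1C | intermediate
28 | (2R,3S)‑2,3‑dimethyloxirane‑2‑carboxylic 2,4,6‑trichlorobenzoic anhydride | O=C(OC(=O)[C@]1(C)O[C@H]1C)c1c(Cl)cc(Cl)cc1Cl | intermediate
29 | (1R,6R,7R,8R,10S)‑14‑acetoxy‑1,10‑epoxy‑8‑{[(2R,3S)‑2,3‑dimethyloxiran‑2‑yl]carbonyloxy}germacra‑4(Z),11(13)‑dien‑12,6‑olide (CNP0232260.6) | C=C1C(=O)O[C@@H]2/C=C(/C)CC[C@H]3O[C@]3(COC(C)=O)C[C@@H](OC(=O)[C@]3(C)O[C@H]3C)[C@@H]12 | target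

## Step count and risks

Total step count: 15. Longest linear sequence: 12 steps (steps 1, 3 to 12 and 15).

The step most likely to fail is step 12. The ten‑membered ring closure has no direct precedent; pinacol dimer, simple aldehyde reduction, direct reduction of the acceptor or the 8‑epimer may result, and the samarium alkoxide must be quenched cold to avoid lactone migration to O8.

The second is step 11, together with the free allyl group during step 10. OsO4 may also attack C4=C5, the allyl group may enter metathesis, and the β,γ‑epoxy aldehyde is labile. The fallback sets out from 14, where the only other alkene is the electron‑poor enal. OsO4 (2 mol%) with N‑methylmorpholine N‑oxide gives [(2S,3R)‑2‑(2,3‑dihydroxypropyl)‑3‑[(3Z)‑3‑methyl‑5‑oxopent‑3‑en‑1‑yl]oxiran‑2‑yl]methyl acetate F1. Et3SiCl and imidazole give the bis(triethylsilyl) ether F2. Vinylation as in step 8 gives the (5S)‑divinyl carbinol F3. Esterification and acetate exchange as in step 9 give the 2‑(bromomethyl)acrylate F4 and then the 2‑(acetoxymethyl)acrylate F5. Metathesis as in step 10, now with no free terminal alkene, gives the bis(triethylsilyloxy) butenolide F6. HF·pyridine removes both silyl groups and gives diol 22, where the route is rejoined; NaIO4 alone then gives 23.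

The third is step 2. Iodide may add to the enoate or isomerise the Z‑alkene, and the iodo acid can close back to the lactone. The fallback sets out from 4 and from purchased (2Z)‑3‑methylpent‑2‑en‑4‑yn‑1‑ol F7, and replaces the Negishi coupling by a B‑alkyl Suzuki coupling. t‑BuMe2SiCl and imidazole give tert‑butyl(dimethyl){[(2Z)‑3‑methylpent‑2‑en‑4‑yn‑1‑yl]oxy}silane F8. Semihydrogenation (H2, Pd/CaCO3 poisoned by Pb(OAc)2, quinoline) gives tert‑butyl(dimethyl){[(2Z)‑3‑methylpenta‑2,4‑dien‑1‑yl]oxy}silane F9. 9‑BBN (1.05 equiv) hydroborates the terminal vinyl group to 9‑[(3Z)‑5‑{[tert‑butyl(dimethyl)silyl]oxy}‑3‑methylpent‑3‑en‑1‑yl]‑9‑borabicyclo[3.3.1]nonane F10 (not isolated). Coupling with 4 (PdCl2(dppf), Cs2CO3, DMF/THF/H2O) gives (2Z)‑2‑[(3Z)‑5‑{[tert‑butyl(dimethyl)silyl]oxy}‑3‑methylpent‑3‑en‑1‑ylidene]pent‑4‑en‑1‑ol F11. Sharpless epoxidation as in step 4 gives [(2S,3R)‑3‑[(3Z)‑5‑{[tert‑butyl(dimethyl)silyl]oxy}‑3‑methylpent‑3‑en‑1‑yl]‑2‑(prop‑2‑en‑1‑yl)oxiran‑2‑yl]methanol F12, and acetylation as in step 7 gives its acetate F13. n‑Bu4NF buffered with AcOH gives [(2S,3R)‑3‑[(3Z)‑5‑hydroxy‑3‑methylpent‑3‑en‑1‑yl]‑2‑(prop‑2‑en‑1‑yl)oxiran‑2‑yl]methyl acetate F14. MnO2 as in step 6 gives 14, where the route is rejoined.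

## Further compounds

F1 | step 11 | [(2S,3R)‑2‑(2,3‑dihydroxypropyl)‑3‑[(3Z)‑3‑methyl‑5‑oxopent‑3‑en‑1‑yl]oxiran‑2‑yl]methyl acetate | O=C/C=C(/C)CC[C@H]1O[C@]1(COC(C)=O)CC(O)CO
F2 | step 11 | [(2S,3R)‑2‑[2,3‑bis(triethylsilyloxy)propyl]‑3‑[(3Z)‑3‑methyl‑5‑oxopent‑3‑en‑1‑yl]oxiran‑2‑yl]methyl acetate | O=C/C=C(/C)CC[C@H]1O[C@]1(COC(C)=O)CC(CO[Si](CC)(CC)CC)O[Si](CC)(CC)CC
F3 | step 11 | [(2S,3R)‑2‑[2,3‑bis(triethylsilyloxy)propyl]‑3‑[(3Z,5S)‑5‑hydroxy‑3‑methylhepta‑3,6‑dien‑1‑yl]oxiran‑2‑yl]methyl acetate | C=C[C@H](O)/C=C(/C)CC[C@H]1O[C@]1(COC(C)=O)CC(CO[Si](CC)(CC)CC)O[Si](CC)(CC)CC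
F4 | step 11 | (3S,4Z)‑7‑[(2R,3S)‑3‑(acetoxymethyl)‑3‑[2,3‑bis(triethylsilyloxy)propyl]oxiran‑2‑yl]‑5‑methylhepta‑1,4‑dien‑3‑yl 2‑(bromomethyl)prop‑2‑enoate | C=C[C@H](OC(=O)C(=C)CBr)/C=C(/C)CC[C@H]1O[C@]1(COC(C)=O)CC(CO[Si](CC)(CC)CC)O[Si](CC)(CC)CC
F5 | step 11 | (3S,4Z)‑7‑[(2R,3S)‑3‑(acetoxymethyl)‑3‑[2,3‑bis(triethylsilyloxy)propyl]oxiran‑2‑yl]‑5‑methylhepta‑1,4‑dien‑3‑yl 2‑(acetoxymethyl)prop‑2‑enoate | C=C[C@H](OC(=O)C(=C)COC(C)=O)/C=C(/C)CC[C@H]1O[C@]1(COC(C)=O)CC(CO[Si](CC)(CC)CC)O[Si](CC)(CC)CC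
F6 | step 11 | {(5R)‑5‑[(1Z)‑4‑[(2R,3S)‑3‑(acetoxymethyl)‑3‑[2,3‑bis(triethylsilyloxy)propyl]oxiran‑2‑yl]‑2‑methylbut‑1‑en‑1‑yl]‑2‑oxo‑2,5‑dihydrofuran‑3‑yl}methyl acetate | O=C1O[C@@H](C=C1COC(C)=O)/C=C(/C)CC[C@H]2O[C@]2(COC(C)=O)CC(CO[Si](CC)(CC)CC)O[Si](CC)(CC)CC
F7 | step 2 | (2Z)‑3‑methylpent‑2‑en‑4‑yn‑1‑ol | OC/C=C(/C)C#C
F8 | step 2 | tert‑butyl(dimethyl){[(2Z)‑3‑methylpent‑2‑en‑4‑yn‑1‑yl]oxy}silane | CC(C)(C)[Si](C)(C)OC/C=C(/C)C#C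
F9 | step 2 | tert‑butyl(dimethyl){[(2Z)‑3‑methylpenta‑2,4‑dien‑1‑yl]oxy}silane | CC(C)(C)[Si](C)(C)OC/C=C(/C)C=C
F10 | step 2 | 9‑[(3Z)‑5‑{[tert‑butyl(dimethyl)silyl]oxy}‑3‑methylpent‑3‑en‑1‑yl]‑9‑borabicyclo[3.3.1]nonane | CC(C)(C)[Si](C)(C)OC/C=C(/C)CCB1C2CCCC1CCC2
F11 | step 2 | (2Z)‑2‑[(3Z)‑5‑{[tert‑butyl(dimethyl)silyl]oxy}‑3‑methylpent‑3‑en‑1‑ylidene]pent‑4‑en‑1‑ol | CC(C)(C)[Si](C)(C)OC/C=C(/C)CC/C=C(\CO)CC=C
F12 | step 2 | [(2S,3R)‑3‑[(3Z)‑5‑{[tert‑butyl(dimethyl)silyl]oxy}‑3‑methylpent‑3‑en‑1‑yl]‑2‑(prop‑2‑en‑1‑yl)oxiran‑2‑yl]methanol | CC(C)(C)[Si](C)(C)OC/C=C(/C)CC[C@H]1O[C@]1(CO)CC=C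
F13 | step 2 | [(2S,3R)‑3‑[(3Z)‑5‑{[tert‑butyl(dimethyl)silyl]oxy}‑3‑methylpent‑3‑en‑1‑yl]‑2‑(prop‑2‑en‑1‑yl)oxiran‑2‑yl]methyl acetate | CC(C)(C)[Si](C)(C)OC/C=C(/C)CC[C@H]1O[C@]1(COC(C)=O)CC=C
F14 | step 2 | [(2S,3R)‑3‑[(3Z)‑5‑hydroxy‑3‑methylpent‑3‑en‑1‑yl]‑2‑(prop‑2‑en‑1‑yl)oxiran‑2‑yl]methyl acetate | OC/C=C(/C)CC[C@H]1O[C@]1(COC(C)=O)CC=C
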